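## Structural features

The target joins two 2-(2-phenylethyl)chromone units. The upper unit is a 5,6,7,8-tetrahydro-4H-chromen-4-one, a γ-pyranone fused through C4a=C8a to a saturated C5–C8 chain; the lower unit is an aromatic 7-hydroxychromone. They are linked by a secondary alkyl aryl ether from C5 to the oxygen on C6'.

Four contiguous oxygenated stereocentres stand on the carbocycle: C5 (S), C6 (S), C7 (R), C8 (S). The C5 and C8 oxygens lie on one face and the cis C6/C7 diol on the other (5,6-trans, 6,7-cis, 7,8-trans).

C5 and C8 are both bonded to the pyranone double bond, so each C–O bond is allylic to a vinylogous ester and H-8 is vinylogously acidic. Ionisation or 1,4-elimination at these positions leads irreversibly to an aromatic chromone. The γ-pyranones are also open to ring cleavage by hard nucleophiles, and the free phenol next to the ether oxygen is oxidisable.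

The real difficulty is the hindered C5–O–aryl bond at a stereocentre, next to three further carbinols, without passing through an enolisable β-aryloxy ketone or an intermediate that aromatises. The key step exploits that C5 and C8 hang on the adjacent pyranone carbons C4a and C8a, and that C6–C7 is the carbocycle bond farthest from the heterocycle. Two 1-oxyallyl arms on a preformed pyranone can therefore be joined at C6=C7 by ring-closing metathesis, and the new alkene then takes up both remaining hydroxyls on the face opposite to the two oxygens already present.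

## Logic of the disconnections

28 ⇐ 27 ⇐ 26. The O–Si bond at C8 and the O–CH2Ar bond at C7' are cut last. Both groups are needed earlier: the silyl ether keeps the C8 oxygen from acting as a nucleophile or leaving group, and the benzyl-type ether leaves only one phenol free for the ether-forming step. The demand is that both removals run without acid strong enough to ionise C5–O and without base strong enough to remove H-8.

26 ⇐ 24. The C6–O and C7–O bonds are cut together. This removes two stereocentres and leaves a cis-5,8-disubstituted 5,8-dihydrochromone in which both allylic oxygens sit on one face. The forward cis-dihydroxylation must come from the opposite face and must be run before 24 can lose its phenol or silanol.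

24 ⇐ 23. The C6=C7 bond is cut, which opens the carbocycle to two vinyl groups on neighbouring pyranone carbons. The gain is that the heterocycle and both stereocentres (C5, C8) exist before the ring is closed, each set independently. The forward metathesis must close a ring between two hindered allylic ethers without alkene migration.

23 ⇐ 22 + 6. The C5–O aryl ether bond is cut, dividing the molecule into its two chromone-type halves. The forward step must form a branched allylic aryl ether with catalyst control of configuration at C5, on an allyl unit flanked by the pyranone carbonyl and the C8 arm, using a phenoxide too weak a base to touch H-8.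

22 ⇐ 20 ⇐ 18 + 19. The carbonate C–O bond and then the C4a–C(alkenyl) bond are cut. This leaves a pyranone carrying a sulfonate leaving group exactly at C4a. The coupling must tolerate the silyl ether and the terminal vinyl group and deliver the E alkene.

18 ⇐ 16 ⇐ 14 + 15. The O–Si bond and then the C8–C7 (carbinol–vinyl) bond are cut, which returns an achiral aldehyde. The forward addition must be enantioselective (vinyl to the Si face, giving 8S) and mild enough to leave the neighbouring triflate intact.

14 ⇐ 13 ⇐ 11. The aldehyde is taken back to a primary alcohol and the triflate to an enolic hydroxyl. The demand is selective sulfonylation of the acidic enol OH in the presence of the primary alcohol.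

11 ⇐ 9 + 10. The C8a–C8 bond is cut. The enolic hydroxyl of 9 directs the one-carbon electrophile to the ring carbon next to it and next to the ring oxygen. The regiochemical problem of the upper unit (C8 arm on C8a, leaving group on C4a, phenethyl on C2) is thereby solved by the substitution pattern of 9 alone.

9 ⇐ 7 + 8. The CH2–CH2Ph bond is cut, which gives a commercial hydroxypyranone. The forward step is a lateral alkylation through a dianion; the carbanion must react in preference to the oxygen.

6 ⇐ 4 + 5. The O–benzyl bond at C7' is cut. The forward alkylation relies on the higher acidity of the 7-OH (para to the carbonyl-bearing ring carbon) over the 6-OH.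

4 ⇐ 1 + 2. The C2'–C3' bond and the O1'–C2' bond of the lower pyranone ring are cut, returning a trihydroxyacetophenone and a three-carbon acyl donor. The forward sequence needs C-acylation of the ketone enolate in the presence of three phenoxides, then cyclodehydration.

## Other disconnections considered

Alternative 1: The cut is at the two C–O bonds of C5 and C8; the carbocycle with C6 and C7 is taken from (−)-shikimic acid as the diene ester A1. The forward key step is a [4+2] addition of singlet oxygen across the diene termini, anti to the acetonide, giving the endoperoxide A2.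
- In favour: C6 and C7 come from the chiral pool with the configuration the target needs, and one diastereoselective step places both remaining oxygens trans to them. No asymmetric catalyst is needed. On stereochemical economy this plan is the better one.
- Against: the carbocycle exists before the heterocycle. The pyranone would have to be grown from the ester carbon and from a vinylic C8a–H that still lacks its oxygen. The two peroxide oxygens must be told apart after O–O cleavage, and the C5 oxygen must then be arylated with retention on a hindered secondary alcohol by a deactivated aryl partner. The 4-oxygenated cyclohexenoate intermediates are as prone to aromatisation as 24, and base would trigger peroxide rearrangement to a hydroxy enone.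
- Comparison: the chosen plan forms the C5–O bond by a catalytic substitution designed for aryl ethers and never needs to build a pyranone on an oxygen-laden ring. Step count would be similar or longer.

Alternative 2: The cut is at C6–O and C7–O of a substrate in which C8 is a masked ketone, the dienone ketal A3. The forward key step is cis-dihydroxylation anti to the C5 aryloxy group, giving the diol ketal A4; ketal hydrolysis and a hydroxyl-directed reduction at C8 would follow.
- In favour: only C5 needs an external source of chirality, no C8 arm and no metathesis catalyst are required, and the diol step obeys the same facial logic as step 13. On the number of asymmetric operations it is the better plan; on the dihydroxylation it is equal.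
- Against: A3 carries a leaving group at C8 and a hydrogen at C5, so traces of acid would turn it into an aromatic 8-methoxychromone. Only one allylic substituent biases the osmylation. The late α-hydroxy ketone at C8 can eliminate the C6 hydroxyl. The C5 aryl ether still has to be made on a doubly activated carbinol, for which no catalytic method as suitable as allylic etherification is at hand.
- Comparison: similar length, lower robustness.

Alternative 3: The cut is at C4a–C5 and C8a–C8. The forward key step is a Diels–Alder addition of the sulfinylpyranone A5 (drawn as the R sulfoxide; the hand at sulfur would have to be matched) to the dioxygenated diene A6, followed by syn-elimination of the sulfenic acid, giving A7.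
- In favour: it is the most convergent plan. Two C–C bonds, the ring and both the C5 and C8 centres arise in one operation, with the cis relation fixed by the E,E geometry of A6 and the auxiliary lost tracelessly. In bond and ring economy it is clearly better than metathesis, which forms one bond and no stereocentre.
- Against: the dienophile is a trisubstituted push–pull alkene of low reactivity. The two oxygen substituents of A6 differ little electronically, so the orientation (which terminus bonds to C4a) is poorly defined. Facial control by a sulfoxide on a pyranone is not assured, a Lewis acid strong enough to activate A5 would ionise A6, and A6 itself, carrying the whole lower chromone on a dienyl ether, is not easy to make in pure E,E form. A7 shares the aromatisation risk of 24.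
- Comparison: the end game is the same as in the chosen plan; the risk is moved into a single step with three selectivity problems.

Key step: step 12

Assumptions and remarks on the chemistry
- The structures of the key-step precursor 23 and product 24 were checked and needed no correction. Their descriptors are (1S)/(1R) in 23 and (5R,8S) in 24. The change from 5R in 24 to 5S in the target is formal, caused by the new oxygen on C6, not an inversion.
- The hand of each chiral controller is named from its usual behaviour with benzaldehyde or cinnamyl substrates: (−)-DAIB for Si-face vinyl delivery, and the (Ra,R,R) phosphoramidite for the R aryl ether. Both are available in either hand should the sense be the reverse.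
- L = (Ra)-1,1'-binaphthalene-2,2'-diyl N,N-bis[(R)-1-phenylethyl]phosphoramidite.
- A start from 2,6-dimethyl-4H-pyran-4-one was weighed and set aside for three reasons. It offers no way to place the C4a substituent next to the oxidised methyl and not next to the phenethyl side. Oxidants such as SeO2 would not tell the methyl from the phenethyl CH2. An aryl vinyl ketone is a poor substrate for asymmetric reduction. The hydroxypyranone 7 settles the first two points through its enolic OH, and the carbinol is made by direct asymmetric vinyl addition.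
- The acyl carbon source for the lower chromone (2) is added to the starting materials.

## Route

Step 1
Reactants: 1 2',4',5'-trihydroxyacetophenone; 2 3-phenylpropanoyl chloride
Product: 4 6,7-dihydroxy-2-(2-phenylethyl)-4H-chromen-4-one, via 5-phenyl-1-(2,4,5-trihydroxyphenyl)pentane-1,3-dione 3 (not isolated)
Conditions: LiN(SiMe3)2 (5.2 equiv), THF, −78 → −10 °C; 2 (1.0 equiv), −78 °C → rt; then AcOH, H2SO4 (1%), 95 °C
Reagents that add atoms: 3-phenylpropanoyl chloride, O=C(Cl)CCc1ccccc1
Why: The polylithiated acetophenone is acylated at the enolate carbon (Claisen-type C-acylation, the phenoxides being far less nucleophilic), and the resulting 1,3-diketone undergoes acid-catalysed cyclodehydration to the chromone; any O-acyl material is cleaved in the acidic stage.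

Step 2
Reactants: 4 6,7-dihydroxy-2-(2-phenylethyl)-4H-chromen-4-one; 5 4-methoxybenzyl chloride
Product: 6 6-hydroxy-7-[(4-methoxyphenyl)methoxy]-2-(2-phenylethyl)-4H-chromen-4-one
Conditions: 5 (1.05 equiv), NaHCO3, NaI (cat.), DMF, 40 °C
Reagents that add atoms: 4-methoxybenzyl chloride, COc1ccc(CCl)cc1
Why: Williamson etherification under a weak base, which ionises only the 7-OH (conjugated through C4a with the C4 carbonyl); the 6-OH, para to the ring oxygen, should stay protonated and unreactive.

Step 3
Reactants: 7 5-hydroxy-2-methyl-4H-pyran-4-one (allomaltol); 8 benzyl bromide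
Product: 9 5-hydroxy-2-(2-phenylethyl)-4H-pyran-4-one
Conditions: LiN(iPr)2 (2.3 equiv), THF–DMPU, −78 °C; 8 (1.0 equiv), −78 → −20 °C; aq. HCl
Reagents that add atoms: benzyl bromide, BrCc1ccccc1
Why: Lateral alkylation of a dianion: the second deprotonation occurs at the vinylogous 2-methyl group and the carbanion, the more basic site, should take the benzyl halide before the oxyanion does, as with other hydroxypyranone dianions.

Step 4
Reactants: 9 5-hydroxy-2-(2-phenylethyl)-4H-pyran-4-one; 10 formaldehyde
Product: 11 3-hydroxy-2-(hydroxymethyl)-6-(2-phenylethyl)-4H-pyran-4-one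
Conditions: aq. CH2O (1.2 equiv), NaOH (1.05 equiv), H2O–MeOH, rt; then HCl to pH 3
Reagents that add atoms: formaldehyde, C=O
Why: Aldol-type hydroxymethylation of the enolate of a 5-hydroxy-4-pyranone, which is nucleophilic only at the ring carbon between the hydroxyl-bearing carbon and the ring oxygen (the kojic acid pattern), so the new carbon goes onto the future C8a.

Step 5
Reactants: 11 3-hydroxy-2-(hydroxymethyl)-6-(2-phenylethyl)-4H-pyran-4-one; 12 N-phenylbis(trifluoromethanesulfonimide)
Product: 13 2-(hydroxymethyl)-4-oxo-6-(2-phenylethyl)-4H-pyran-3-yl trifluoromethanesulfonate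
Conditions: 12 (1.05 equiv), Et3N (1.2 equiv), CH2Cl2, 0 °C → rt
Reagents that add atoms: N-phenylbis(trifluoromethanesulfonimide), O=S(=O)(N(c1ccccc1)S(=O)(=O)C(F)(F)F)C(F)(F)F
Why: Sulfonylation of the acidic enolic hydroxyl; this mild triflyl donor reacts with phenol-type oxyanions and should leave the un-ionised primary alcohol alone.

Step 6
Reactants: 13 2-(hydroxymethyl)-4-oxo-6-(2-phenylethyl)-4H-pyran-3-yl trifluoromethanesulfonate
Product: 14 2-formyl-4-oxo-6-(2-phenylethyl)-4H-pyran-3-yl trifluoromethanesulfonate
Conditions: Dess–Martin periodinane (1.2 equiv), NaHCO3, CH2Cl2, 0 °C → rt; used crude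
Reagents that add atoms: none
Why: Neutral hypervalent-iodine oxidation of a primary alcohol to the aldehyde; no over-oxidation is expected and the triflate and pyranone are inert.

Step 7
Reactants: 14 2-formyl-4-oxo-6-(2-phenylethyl)-4H-pyran-3-yl trifluoromethanesulfonate; 15 vinylmagnesium bromide
Product: 16 2-[(1S)-1-hydroxyprop-2-en-1-yl]-4-oxo-6-(2-phenylethyl)-4H-pyran-3-yl trifluoromethanesulfonate
Conditions: (CH2=CH)2Zn [from CH2=CHMgBr (2.4 equiv), ZnCl2 (1.2 equiv), Et2O, then 1,4-dioxane to remove MgBrCl], (−)-DAIB (10 mol %), toluene, −20 → 0 °C; aq. NH4Cl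
Reagents that add atoms: divinylzinc, C=C[Zn]C=C (made from vinylmagnesium bromide, C=C[Mg]Br)
Why: Amino-alcohol-catalysed enantioselective addition of an alkenylzinc to an aldehyde; the chiral zinc alkoxide complex should deliver the vinyl group to the Si face, setting the future C8 as S, and the salt-free organozinc has no uncatalysed pathway and does not attack the triflate.

Step 8
Reactants: 16 2-[(1S)-1-hydroxyprop-2-en-1-yl]-4-oxo-6-(2-phenylethyl)-4H-pyran-3-yl trifluoromethanesulfonate; 17 tert-butyl(chloro)dimethylsilane
Product: 18 2-[(1S)-1-{[tert-butyl(dimethyl)silyl]oxy}prop-2-en-1-yl]-4-oxo-6-(2-phenylethyl)-4H-pyran-3-yl trifluoromethanesulfonate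
Conditions: 17 (1.5 equiv), imidazole (3 equiv), DMF, rt
Reagents that add atoms: tert-butyl(chloro)dimethylsilane, CC(C)(C)[Si](C)(C)Cl
Why: Standard silylation of a secondary alcohol under weakly basic conditions that cannot remove the carbinol hydrogen, so the stereocentre is untouched.

Step 9
Reactants: 18 the silyl ether triflate from step 8; 19 (2E)-3-(4,4,5,5-tetramethyl-1,3,2-dioxaborolan-2-yl)prop-2-en-1-ol
Product: 20 2-[(1S)-1-{[tert-butyl(dimethyl)silyl]oxy}prop-2-en-1-yl]-3-[(1E)-3-hydroxyprop-1-en-1-yl]-6-(2-phenylethyl)-4H-pyran-4-one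
Conditions: 19 (1.3 equiv), Pd(dppf)Cl2 (5 mol %), K3PO4 (2 equiv), 1,4-dioxane–H2O (10:1), 60 °C
Reagents that add atoms: (2E)-3-(4,4,5,5-tetramethyl-1,3,2-dioxaborolan-2-yl)prop-2-en-1-ol, OC/C=C/B1OC(C)(C)C(C)(C)O1
Why: Suzuki–Miyaura coupling of an electron-poor enol triflate (a pyranone 3-triflate) with an alkenylboronate, with retention of the E geometry; the phosphate base is too weak to remove the hydrogen on the silyloxy carbon.

Step 10
Reactants: 20 the allylic alcohol from step 9; 21 methyl chloroformate
Product: 22 (2E)-3-{2-[(1S)-1-{[tert-butyl(dimethyl)silyl]oxy}prop-2-en-1-yl]-4-oxo-6-(2-phenylethyl)-4H-pyran-3-yl}prop-2-en-1-yl methyl carbonate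
Conditions: 21 (1.5 equiv), pyridine, CH2Cl2, 0 °C
Reagents that add atoms: methyl chloroformate, COC(=O)Cl
Why: Acylation of the primary allylic alcohol to the carbonate, the leaving group needed for iridium allyl formation.

Step 11
Reactants: 22 the linear allylic methyl carbonate from step 10; 6 6-hydroxy-7-[(4-methoxyphenyl)methoxy]-2-(2-phenylethyl)-4H-chromen-4-one
Product: 23 2-[(1S)-1-{[tert-butyl(dimethyl)silyl]oxy}prop-2-en-1-yl]-3-[(1R)-1-({7-[(4-methoxyphenyl)methoxy]-4-oxo-2-(2-phenylethyl)-4H-chromen-6-yl}oxy)prop-2-en-1-yl]-6-(2-phenylethyl)-4H-pyran-4-one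
Conditions: [Ir(cod)Cl]2 (2 mol %), (Ra,R,R)-L (4 mol %), n-PrNH2 (activation at 50 °C, then evaporated); LiOAr from 6 (1.3 equiv) and LiN(SiMe3)2 (1.3 equiv); THF, 40 °C
Reagents that add atoms: compound 6 as its lithium aryloxide, O=c1cc(CCc2ccccc2)oc2cc(OCc3ccc(OC)cc3)c(O)cc12
Why: Iridium-phosphoramidite-catalysed allylic etherification: the cyclometalated iridium allyl complex is attacked by the aryloxide at the substituted terminus, and the ligand should fix the face so that the branched ether forms with R configuration at the future C5. The weakly basic phenoxide cannot epimerise the silyloxy centre, and no β-aryloxy ketone is involved.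

Step 12
Reactants: 23 the diene from step 11
Product: 24 (5R,8S)-8-{[tert-butyl(dimethyl)silyl]oxy}-5-({7-[(4-methoxyphenyl)methoxy]-4-oxo-2-(2-phenylethyl)-4H-chromen-6-yl}oxy)-2-(2-phenylethyl)-5,8-dihydro-4H-chromen-4-one
Conditions: second-generation Grubbs catalyst RuCl2(=CHPh)(H2IMes)(PCy3) (5–10 mol %), 1,4-benzoquinone (10 mol %), degassed CH2Cl2 (5 mM), 40 °C; ethyl vinyl ether quench; fast filtration through Et3N-deactivated silica; used at once
Reagents that add atoms: none
Why: The ruthenium benzylidene exchanges with one terminal vinyl group to give a ruthenium alkylidene, which adds to the second vinyl group in an intramolecular [2+2] step; cycloreversion of the ruthenacyclobutane releases the C6=C7 alkene and a ruthenium methylidene, and loss of ethylene drives the cycle. The closest known reaction type is ring-closing metathesis of 1,7-dienes to cyclohexenes, in particular of ortho-bis(1-oxyallyl)arenes to 1,4-dioxygenated 1,4-dihydronaphthalenes. The one ring formed is the six-membered carbocycle C4a–C5–C6–C7–C8–C8a, closed by joining the two alkene termini held side by side on the planar pyranone, which makes closure entropically easy. No stereocentre is formed: C5 (R) and C8 (S) are carried over unchanged from 23, and their cis relation follows from the two independently set centres. The selectivity needed is chemoselectivity, that is ring closure without double-bond migration and without 1,4-elimination of the phenol or silanol to an aromatic chromone. The neutral non-basic medium, the benzoquinone that intercepts ruthenium hydrides, the poor leaving-group ability of the silyl ether and the immediate use of 24 should secure it; dilution suppresses cross-metathesis of the terminal alkenes.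

Step 13
Reactants: 24 the dihydrochromone from step 12; 25 N-methylmorpholine N-oxide
Product: 26 (5S,6S,7R,8S)-8-{[tert-butyl(dimethyl)silyl]oxy}-6,7-dihydroxy-5-({7-[(4-methoxyphenyl)methoxy]-4-oxo-2-(2-phenylethyl)-4H-chromen-6-yl}oxy)-2-(2-phenylethyl)-5,6,7,8-tetrahydro-4H-chromen-4-one
Conditions: OsO4 (5 mol %), 25 (1.5 equiv), acetone–H2O (8:1), 0 °C → rt; aq. Na2SO3
Reagents that add atoms: OsO4, O=[Os](=O)(=O)=O (transfers both oxygens); N-methylmorpholine N-oxide, C[N+]1([O-])CCOCC1 (restores the oxidant)
Why: Catalytic cis-dihydroxylation by a [3+2] osmate ester; OsO4 adds anti to allylic oxygen substituents, and here both the C5 aryloxy and the bulky C8 silyloxy group shield the same face, so both hydroxyls should enter trans to their neighbours (6S,7R). The tetrasubstituted, electron-poor pyranone alkenes are inert.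

Step 14
Reactants: 26 the diol from step 13
Product: 27 (5S,6S,7R,8S)-8-{[tert-butyl(dimethyl)silyl]oxy}-6,7-dihydroxy-5-{[7-hydroxy-4-oxo-2-(2-phenylethyl)-4H-chromen-6-yl]oxy}-2-(2-phenylethyl)-5,6,7,8-tetrahydro-4H-chromen-4-one
Conditions: DDQ (1.5 equiv), CH2Cl2–pH 7 phosphate buffer (10:1), 0 °C → rt
Reagents that add atoms: none
Why: Oxidative cleavage of the 4-methoxybenzyl ether by hydride abstraction from the electron-rich benzylic position and hydrolysis of the oxocarbenium ion. The buffered neutral medium avoids both ionisation at C5 and deprotonation at C8, and the carbinol carbons, attached to an electron-poor pyranone, are not oxidised.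

Step 15
Reactants: 27 the silyl ether from step 14
Product: 28 (5S,6S,7R,8S)-6,7,8-trihydroxy-5-{[7-hydroxy-4-oxo-2-(2-phenylethyl)-4H-chromen-6-yl]oxy}-2-(2-phenylethyl)-5,6,7,8-tetrahydro-4H-chromen-4-one (CNP0248258.1)
Conditions: HF·pyridine, pyridine–THF, 0 °C → rt; quench with Me3SiOMe
Reagents that add atoms: none
Why: Fluoride-driven desilylation in a buffered, weakly acidic medium; the strong Si–F bond cleaves Si–O without the basicity of naked fluoride, so C8 is not epimerised and the C5 ether is not ionised.

## Compound list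

1 | 1-(2,4,5-trihydroxyphenyl)ethan-1-one (2',4',5'-trihydroxyacetophenone) | CC(=O)c1cc(O)c(O)cc1O | starting material
2 | 3-phenylpropanoyl chloride | O=C(Cl)CCc1ccccc1 | starting material
3 | 5-phenyl-1-(2,4,5-trihydroxyphenyl)pentane-1,3-dione | O=C(CC(=O)CCc1ccccc1)c1cc(O)c(O)cc1O | intermediate (not isolated)
4 | 6,7-dihydroxy-2-(2-phenylethyl)-4H-chromen-4-one | O=c1cc(CCc2ccccc2)oc2cc(O)c(O)cc12 | intermediate
5 | 1-(chloromethyl)-4-methoxybenzene (4-methoxybenzyl chloride) | COc1ccc(CCl)cc1 | starting material
6 | 6-hydroxy-7-[(4-methoxyphenyl)methoxy]-2-(2-phenylethyl)-4H-chromen-4-one | O=c1cc(CCc2ccccc2)oc2cc(OCc3ccc(OC)cc3)c(O)cc12 | intermediate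
7 | 5-hydroxy-2-methyl-4H-pyran-4-one (allomaltol) | Cc1cc(=O)c(O)co1 | starting material
8 | benzyl bromide | BrCc1ccccc1 | starting material
9 | 5-hydroxy-2-(2-phenylethyl)-4H-pyran-4-one | O=c1cc(CCc2ccccc2)occ1O | intermediate
10 | formaldehyde | C=O | starting material
11 | 3-hydroxy-2-(hydroxymethyl)-6-(2-phenylethyl)-4H-pyran-4-one | O=c1cc(CCc2ccccc2)oc(CO)c1O | intermediate
12 | N-phenylbis(trifluoromethanesulfonimide) | O=S(=O)(N(c1ccccc1)S(=O)(=O)C(F)(F)F)C(F)(F)F | starting material
13 | 2-(hydroxymethyl)-4-oxo-6-(2-phenylethyl)-4H-pyran-3-yl trifluoromethanesulfonate | O=c1cc(CCc2ccccc2)oc(CO)c1OS(=O)(=O)C(F)(F)F | intermediate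
14 | 2-formyl-4-oxo-6-(2-phenylethyl)-4H-pyran-3-yl trifluoromethanesulfonate | O=Cc1oc(CCc2ccccc2)cc(=O)c1OS(=O)(=O)C(F)(F)F | intermediate
15 | vinylmagnesium bromide | C=C[Mg]Br | starting material
16 | 2-[(1S)-1-hydroxyprop-2-en-1-yl]-4-oxo-6-(2-phenylethyl)-4H-pyran-3-yl trifluoromethanesulfonate | O=c1cc(CCc2ccccc2)oc([C@@H](O)C=C)c1OS(=O)(=O)C(F)(F)F | intermediate
17 | tert-butyl(chloro)dimethylsilane | CC(C)(C)[Si](C)(C)Cl | starting material
18 | 2-[(1S)-1-{[tert-butyl(dimethyl)silyl]oxy}prop-2-en-1-yl]-4-oxo-6-(2-phenylethyl)-4H-pyran-3-yl trifluoromethanesulfonate | O=c1cc(CCc2ccccc2)oc([C@@H](O[Si](C)(C)C(C)(C)C)C=C)c1OS(=O)(=O)C(F)(F)F | intermediate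
19 | (2E)-3-(4,4,5,5-tetramethyl-1,3,2-dioxaborolan-2-yl)prop-2-en-1-ol | OC/C=C/B1OC(C)(C)C(C)(C)O1 | starting material
20 | 2-[(1S)-1-{[tert-butyl(dimethyl)silyl]oxy}prop-2-en-1-yl]-3-[(1E)-3-hydroxyprop-1-en-1-yl]-6-(2-phenylethyl)-4H-pyran-4-one | O=c1cc(CCc2ccccc2)oc([C@@H](O[Si](C)(C)C(C)(C)C)C=C)c1/C=C/CO | intermediate
21 | methyl chloroformate | COC(=O)Cl | starting material
22 | (2E)-3-{2-[(1S)-1-{[tert-butyl(dimethyl)silyl]oxy}prop-2-en-1-yl]-4-oxo-6-(2-phenylethyl)-4H-pyran-3-yl}prop-2-en-1-yl methyl carbonate | O=c1cc(CCc2ccccc2)oc([C@@H](O[Si](C)(C)C(C)(C)C)C=C)c1/C=C/COC(=O)OC | intermediate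
23 | 2-[(1S)-1-{[tert-butyl(dimethyl)silyl]oxy}prop-2-en-1-yl]-3-[(1R)-1-({7-[(4-methoxyphenyl)methoxy]-4-oxo-2-(2-phenylethyl)-4H-chromen-6-yl}oxy)prop-2-en-1-yl]-6-(2-phenylethyl)-4H-pyran-4-one | O=c1cc(CCc2ccccc2)oc([C@@H](O[Si](C)(C)C(C)(C)C)C=C)c1[C@H](Oc1cc2c(=O)cc(CCc3ccccc3)oc2cc1OCc1ccc(OC)cc1)C=C | intermediate
24 | (5R,8S)-8-{[tert-butyl(dimethyl)silyl]oxy}-5-({7-[(4-methoxyphenyl)methoxy]-4-oxo-2-(2-phenylethyl)-4H-chromen-6-yl}oxy)-2-(2-phenylethyl)-5,8-dihydro-4H-chromen-4-one | O=c1cc(CCc2ccccc2)oc2c1[C@H](Oc1cc3c(=O)cc(CCc4ccccc4)oc3cc1OCc1ccc(OC)cc1)C=C[C@@H]2O[Si](C)(C)C(C)(C)C | intermediate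
25 | N-methylmorpholine N-oxide | C[N+]1([O-])CCOCC1 | starting material
26 | (5S,6S,7R,8S)-8-{[tert-butyl(dimethyl)silyl]oxy}-6,7-dihydroxy-5-({7-[(4-methoxyphenyl)methoxy]-4-oxo-2-(2-phenylethyl)-4H-chromen-6-yl}oxy)-2-(2-phenylethyl)-5,6,7,8-tetrahydro-4H-chromen-4-one | O=c1cc(CCc2ccccc2)oc2c1[C@H](Oc1cc3c(=O)cc(CCc4ccccc4)oc3cc1OCc1ccc(OC)cc1)[C@@H](O)[C@@H](O)[C@@H]2O[Si](C)(C)C(C)(C)C | intermediate
27 | (5S,6S,7R,8S)-8-{[tert-butyl(dimethyl)silyl]oxy}-6,7-dihydroxy-5-{[7-hydroxy-4-oxo-2-(2-phenylethyl)-4H-chromen-6-yl]oxy}-2-(2-phenylethyl)-5,6,7,8-tetrahydro-4H-chromen-4-one | O=c1cc(CCc2ccccc2)oc2c1[C@H](Oc1cc3c(=O)cc(CCc4ccccc4)oc3cc1O)[C@@H](O)[C@@H](O)[C@@H]2O[Si](C)(C)C(C)(C)C | intermediate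
28 | (5S,6S,7R,8S)-6,7,8-trihydroxy-5-{[7-hydroxy-4-oxo-2-(2-phenylethyl)-4H-chromen-6-yl]oxy}-2-(2-phenylethyl)-5,6,7,8-tetrahydro-4H-chromen-4-one | O=c1cc(CCc2ccccc2)oc2c1[C@H](Oc1cc3c(=O)cc(CCc4ccccc4)oc3cc1O)[C@@H](O)[C@@H](O)[C@@H]2O | target

## Step count and least certain steps

Total: 15 steps. Longest linear sequence: 13 steps (steps 3–15, from 7). The lower unit takes 2 steps (steps 1–2) and joins at step 11.

Step 12 (key step). Most likely failure: slow initiation at two hindered allylic ethers, leaving time for ruthenium-hydride-mediated alkene migration or for 1,4-elimination of the phenol with aromatisation. Fallback, from 23 to 28: the silyl group is removed first with HF·pyridine to give the free carbinol 3-[(1R)-1-({7-[(4-methoxyphenyl)methoxy]-4-oxo-2-(2-phenylethyl)-4H-chromen-6-yl}oxy)prop-2-en-1-yl]-2-[(1S)-1-hydroxyprop-2-en-1-yl]-6-(2-phenylethyl)-4H-pyran-4-one F1. Its free allylic hydroxyl is known to accelerate metathesis. Ring closure with the second-generation Hoveyda–Grubbs catalyst RuCl2(=CH-C6H4-2-OiPr)(H2IMes) would give (5R,8S)-8-hydroxy-5-({7-[(4-methoxyphenyl)methoxy]-4-oxo-2-(2-phenylethyl)-4H-chromen-6-yl}oxy)-2-(2-phenylethyl)-5,8-dihydro-4H-chromen-4-one F2. OsO4 with N-methylmorpholine N-oxide, again anti to both allylic oxygens, would give (5S,6S,7R,8S)-6,7,8-trihydroxy-5-({7-[(4-methoxyphenyl)methoxy]-4-oxo-2-(2-phenylethyl)-4H-chromen-6-yl}oxy)-2-(2-phenylethyl)-5,6,7,8-tetrahydro-4H-chromen-4-one F3, and DDQ in buffered CH2Cl2 would then give 28. The number of steps is unchanged.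

Step 11. Most likely failure: the allyl terminus is flanked by the pyranone carbonyl and the silyloxyallyl arm, so attack may shift to the unhindered terminus (linear ether) or the allyl complex may form too slowly; enantioselectivity may also fall. Fallback, from 20 to 23, by stoichiometric known chemistry:
- Titanium-tartrate epoxidation of 20 (Ti(OiPr)4, D-(−)-diethyl tartrate, t-BuOOH) to 2-[(1S)-1-{[tert-butyl(dimethyl)silyl]oxy}prop-2-en-1-yl]-3-[(2R,3R)-3-(hydroxymethyl)oxiran-2-yl]-6-(2-phenylethyl)-4H-pyran-4-one F4.
- Conversion to the iodide with I2, PPh3 and imidazole, giving 2-[(1S)-1-{[tert-butyl(dimethyl)silyl]oxy}prop-2-en-1-yl]-3-[(2R,3S)-3-(iodomethyl)oxiran-2-yl]-6-(2-phenylethyl)-4H-pyran-4-one F5.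
- Reductive opening with Zn in buffered ethanol to the branched alcohol 2-[(1S)-1-{[tert-butyl(dimethyl)silyl]oxy}prop-2-en-1-yl]-3-[(1S)-1-hydroxyprop-2-en-1-yl]-6-(2-phenylethyl)-4H-pyran-4-one F6.
- Mitsunobu etherification with 6 (PPh3, diisopropyl azodicarboxylate), with inversion, to 23.

Step 7. Most likely failure: poor facial discrimination, because the ring oxygen and the triflate can chelate zinc and disturb the amino-alcohol transition state, or an uncatalysed background addition. Fallback, from 14 to 16: plain addition of CH2=CHMgBr at −78 °C gives the racemic carbinol 2-(1-hydroxyprop-2-en-1-yl)-4-oxo-6-(2-phenylethyl)-4H-pyran-3-yl trifluoromethanesulfonate F9. Kinetic resolution with immobilised Candida antarctica lipase B and vinyl acetate should acylate the R enantiomer, by the empirical rule for secondary alcohols with one large and one medium group. This gives 2-[(1R)-1-(acetyloxy)prop-2-en-1-yl]-4-oxo-6-(2-phenylethyl)-4H-pyran-3-yl trifluoromethanesulfonate F10 and leaves 16, at the cost of half the material.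

Step 3. Most likely failure: incomplete formation of the dianion, followed by O-benzylation of the enolic oxygen or C-benzylation at the ring carbon next to it. Fallback, from 7 to 9: O-benzylation with 8 and K2CO3 gives 5-(benzyloxy)-2-methyl-4H-pyran-4-one F7. Lateral deprotonation with LiN(SiMe3)2 and alkylation with 8 gives 5-(benzyloxy)-2-(2-phenylethyl)-4H-pyran-4-one F8. Hydrogenolysis over Pd/C returns 9 (two extra steps).

Step 1. Most likely failure: ketene formation from the aliphatic acyl chloride under excess amide base, or O-acylation of the air-sensitive polyphenoxide, lowering the amount of C-acylated diketone. Fallback, from 1 to 4: exhaustive O-acylation with 2 in pyridine gives 2-acetylbenzene-1,4,5-triyl tris(3-phenylpropanoate) F11. Baker–Venkataraman rearrangement with KOH in pyridine gives 4-hydroxy-5-(3-oxo-5-phenylpentanoyl)-1,2-phenylene bis(3-phenylpropanoate) F12. Heating in AcOH–H2SO4 cyclises and cleaves the remaining esters to give 4 (two extra steps).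

## Further compounds

F1 | step 12 | 3-[(1R)-1-({7-[(4-methoxyphenyl)methoxy]-4-oxo-2-(2-phenylethyl)-4H-chromen-6-yl}oxy)prop-2-en-1-yl]-2-[(1S)-1-hydroxyprop-2-en-1-yl]-6-(2-phenylethyl)-4H-pyran-4-one | O=c1cc(CCc2ccccc2)oc([C@@H](O)C=C)c1[C@H](Oc1cc2c(=O)cc(CCc3ccccc3)oc2cc1OCc1ccc(OC)cc1)C=C
F2 | step 12 | (5R,8S)-8-hydroxy-5-({7-[(4-methoxyphenyl)methoxy]-4-oxo-2-(2-phenylethyl)-4H-chromen-6-yl}oxy)-2-(2-phenylethyl)-5,8-dihydro-4H-chromen-4-one | O=c1cc(CCc2ccccc2)oc2c1[C@H](Oc1cc3c(=O)cc(CCc4ccccc4)oc3cc1OCc1ccc(OC)cc1)C=C[C@@H]2O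
F3 | step 12 | (5S,6S,7R,8S)-6,7,8-trihydroxy-5-({7-[(4-methoxyphenyl)methoxy]-4-oxo-2-(2-phenylethyl)-4H-chromen-6-yl}oxy)-2-(2-phenylethyl)-5,6,7,8-tetrahydro-4H-chromen-4-one | O=c1cc(CCc2ccccc2)oc2c1[C@H](Oc1cc3c(=O)cc(CCc4ccccc4)oc3cc1OCc1ccc(OC)cc1)[C@@H](O)[C@@H](O)[C@@H]2O
F4 | step 11 | 2-[(1S)-1-{[tert-butyl(dimethyl)silyl]oxy}prop-2-en-1-yl]-3-[(2R,3R)-3-(hydroxymethyl)oxiran-2-yl]-6-(2-phenylethyl)-4H-pyran-4-one | O=c1cc(CCc2ccccc2)oc([C@@H](O[Si](C)(C)C(C)(C)C)C=C)c1[C@H]1O[C@@H]1CO
F5 | step 11 | 2-[(1S)-1-{[tert-butyl(dimethyl)silyl]oxy}prop-2-en-1-yl]-3-[(2R,3S)-3-(iodomethyl)oxiran-2-yl]-6-(2-phenylethyl)-4H-pyran-4-one | O=c1cc(CCc2ccccc2)oc([C@@H](O[Si](C)(C)C(C)(C)C)C=C)c1[C@H]1O[C@@H]1CI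
F6 | step 11 | 2-[(1S)-1-{[tert-butyl(dimethyl)silyl]oxy}prop-2-en-1-yl]-3-[(1S)-1-hydroxyprop-2-en-1-yl]-6-(2-phenylethyl)-4H-pyran-4-one | O=c1cc(CCc2ccccc2)oc([C@@H](O[Si](C)(C)C(C)(C)C)C=C)c1[C@@H](O)C=C
F7 | step 3 | 5-(benzyloxy)-2-methyl-4H-pyran-4-one | Cc1cc(=O)c(OCc2ccccc2)co1
F8 | step 3 | 5-(benzyloxy)-2-(2-phenylethyl)-4H-pyran-4-one | O=c1cc(CCc2ccccc2)occ1OCc1ccccc1
F9 | step 7 | 2-(1-hydroxyprop-2-en-1-yl)-4-oxo-6-(2-phenylethyl)-4H-pyran-3-yl trifluoromethanesulfonate (racemate) | O=c1cc(CCc2ccccc2)oc(C(O)C=C)c1OS(=O)(=O)C(F)(F)F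
F10 | step 7 | 2-[(1R)-1-(acetyloxy)prop-2-en-1-yl]-4-oxo-6-(2-phenylethyl)-4H-pyran-3-yl trifluoromethanesulfonate | O=c1cc(CCc2ccccc2)oc([C@H](OC(C)=O)C=C)c1OS(=O)(=O)C(F)(F)F
F11 | step 1 | 2-acetylbenzene-1,4,5-triyl tris(3-phenylpropanoate) | CC(=O)c1cc(OC(=O)CCc2ccccc2)c(OC(=O)CCc2ccccc2)cc1OC(=O)CCc1ccccc1
F12 | step 1 | 4-hydroxy-5-(3-oxo-5-phenylpentanoyl)-1,2-phenylene bis(3-phenylpropanoate) | O=C(CC(=O)CCc1ccccc1)c1cc(OC(=O)CCc2ccccc2)c(OC(=O)CCc2ccccc2)cc1O
A1 | alternative 1 | methyl (3R,4S)-3,4-(isopropylidenedioxy)cyclohexa-1,5-diene-1-carboxylate | COC(=O)C1=C[C@H]2OC(C)(C)O[C@H]2C=C1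
A2 | alternative 1 | methyl 5,6-(isopropylidenedioxy)-2,3-dioxabicyclo[2.2.2]oct-7-ene-7-carboxylate, peroxide bridge anti to the acetonide | COC(=O)C1=C[C@H]2OO[C@@H]1[C@H]1OC(C)(C)O[C@@H]21
A3 | alternative 2 | (5R)-8,8-dimethoxy-5-({7-[(4-methoxyphenyl)methoxy]-4-oxo-2-(2-phenylethyl)-4H-chromen-6-yl}oxy)-2-(2-phenylethyl)-5,8-dihydro-4H-chromen-4-one | O=c1cc(CCc2ccccc2)oc2c1[C@H](Oc1cc3c(=O)cc(CCc4ccccc4)oc3cc1OCc1ccc(OC)cc1)C=CC2(OC)OC
A4 | alternative 2 | (5S,6S,7R)-6,7-dihydroxy-8,8-dimethoxy-5-({7-[(4-methoxyphenyl)methoxy]-4-oxo-2-(2-phenylethyl)-4H-chromen-6-yl}oxy)-2-(2-phenylethyl)-5,6,7,8-tetrahydro-4H-chromen-4-one | O=c1cc(CCc2ccccc2)oc2c1[C@H](Oc1cc3c(=O)cc(CCc4ccccc4)oc3cc1OCc1ccc(OC)cc1)[C@@H](O)[C@@H](O)C2(OC)OC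
A5 | alternative 3 | 3-[(R)-4-methylbenzenesulfinyl]-6-(2-phenylethyl)-4H-pyran-4-one | O=c1cc(CCc2ccccc2)occ1[S@](=O)c1ccc(C)cc1
A6 | alternative 3 | (1E,3E)-4-({7-[(4-methoxyphenyl)methoxy]-4-oxo-2-(2-phenylethyl)-4H-chromen-6-yl}oxy)buta-1,3-dien-1-yl benzoate | O=C(O/C=C/C=C/Oc1cc2c(=O)cc(CCc3ccccc3)oc2cc1OCc1ccc(OC)cc1)c1ccccc1
A7 | alternative 3 | (5R,8S)-5-({7-[(4-methoxyphenyl)methoxy]-4-oxo-2-(2-phenylethyl)-4H-chromen-6-yl}oxy)-4-oxo-2-(2-phenylethyl)-5,8-dihydro-4H-chromen-8-yl benzoate | O=c1cc(CCc2ccccc2)oc2c1[C@H](Oc1cc3c(=O)cc(CCc4ccccc4)oc3cc1OCc1ccc(OC)cc1)C=C[C@@H]2OC(=O)c1ccccc1
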